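**Retrosynthetic overview**

1. Target 29 ← global deprotection of 28 ← C3 aroylation (C3 lithiation, aroyl chloride 27) ← C5 bridgehead geranylation of vinylogous ester 22.
2. 22 ← C7 exo prenyl, built up from the equilibrated C7 aldehyde 19 ← C7 ketone 16 ← C4 allylic oxidation of enol ether 15.
3. Ring B (C1–C8–C7–C6–C5–C9) of 15 ← cleavage of the C6–C9 bond of methoxycyclopropyl ketone 13 (donor OMe on C9, acceptor C7=O).
4. 13 ← copper-carbene cyclopropanation of diazoketone 12 (forms C6–C5 and C6–C9). Feature used: the C9 bridge ketone and its bridgeheads C1/C5 map onto ring A (C1–C2–C3–C4–C5–C9) as a 2,6-dimethoxycyclohexa-2,5-diene with C1 on the mirror plane and C2=C3 / C9=C5 enantiotopic.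
5. 12 ← acid 10 ← Arndt–Eistert homologation and α,α-dimethylation ← Birch reductive prenylation of 2,6-dimethoxybenzoic acid 1. Ring order: ring A (from the arene), then cyclopentanone and cyclopropane together (step 7), then ring B by fragmentation (step 8).

Key step: step 7

Remarks on the chemistry:
- Locants of all bicyclic compounds follow the target skeleton: C1 prenyl bridgehead, C2–C3–C4 bridge, C5 geranyl bridgehead, C6–C7–C8 bridge, C9 bridge carbon. CIP descriptors are worked out for each structure, so they change with substituent priority although the spatial arrangement at C1 and C5 stays the same.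
- The (S,S) ligand is assumed to select the C9=C5 enol ether that gives 13; if the sense of induction is the opposite, the (R,R) ligand is used.
- The target is written as one tautomer of its enolised triketone.

**Route**

Step 1
Reactants: 1 2,6-dimethoxybenzoic acid; 2 prenyl bromide (1-bromo-3-methylbut-2-ene)
Product: 3 2,6-dimethoxy-1-(3-methylbut-2-en-1-yl)cyclohexa-2,5-diene-1-carboxylic acid
Conditions: Li (3.2 equiv), NH3(l)/THF, −78 °C; then 2, −78 to −33 °C; NH4Cl; cold work-up at pH 5, crude acid used at once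
Reagents that add atoms: none
Why: Birch reduction of the benzoate gives the 1,4-dihydro carboxylate enolate (C4 protonated by ammonia), which is alkylated at C1 between the two methoxy-bearing carbons, a Birch reductive alkylation as known for ortho-alkoxybenzoic acids; no stereocentre is formed.

Step 2
Reactants: 3 2,6-dimethoxy-1-(3-methylbut-2-en-1-yl)cyclohexa-2,5-diene-1-carboxylic acid
Product: 5 2-diazo-1-[2,6-dimethoxy-1-(3-methylbut-2-en-1-yl)cyclohexa-2,5-dien-1-yl]ethan-1-one, via acid chloride 4 (not isolated)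
Conditions: 1-chloro-N,N,2-trimethylprop-1-en-1-amine, CH2Cl2, 0 °C; then CH2N2 (excess), Et2O, 0 °C to rt
Reagents that add atoms: diazomethane, C=[N+]=[N-]
Why: The α-chloroenamine makes the acid chloride without free HCl, so the two enol ethers survive, and diazomethane is then C-acylated (first stage of the Arndt–Eistert homologation) while a second equivalent takes up the HCl.

Step 3
Reactants: 5 2-diazo-1-[2,6-dimethoxy-1-(3-methylbut-2-en-1-yl)cyclohexa-2,5-dien-1-yl]ethan-1-one
Product: 7 methyl 2-[2,6-dimethoxy-1-(3-methylbut-2-en-1-yl)cyclohexa-2,5-dien-1-yl]acetate, via ketene 6 (not isolated)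
Conditions: hν (350 nm, Pyrex), MeOH, rt
Reagents that add atoms: methanol, CO
Why: Photochemical Wolff rearrangement moves the quaternary ring carbon to the carbene carbon with loss of N2, and methanol traps the ketene; light is chosen over a metal catalyst so that no metal carbene can add to the nearby alkenes.

Step 4
Reactants: 7 methyl 2-[2,6-dimethoxy-1-(3-methylbut-2-en-1-yl)cyclohexa-2,5-dien-1-yl]acetate
Product: 9 methyl 2-[2,6-dimethoxy-1-(3-methylbut-2-en-1-yl)cyclohexa-2,5-dien-1-yl]-2-methylpropanoate, via monomethyl ester 8 (not isolated)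
Conditions: LiN(i-Pr)2, THF, −78 °C; MeI; then LiN(i-Pr)2, THF/DMPU, −78 °C; MeI, −78 to 0 °C
Reagents that add atoms: iodomethane, CI
Why: Two ester enolate alkylations at the only enolisable carbon build the gem-dimethyl carbon C8 next to quaternary C1 with the smallest electrophile available; the product is achiral.

Step 5
Reactants: 9 methyl 2-[2,6-dimethoxy-1-(3-methylbut-2-en-1-yl)cyclohexa-2,5-dien-1-yl]-2-methylpropanoate
Product: 10 2-[2,6-dimethoxy-1-(3-methylbut-2-en-1-yl)cyclohexa-2,5-dien-1-yl]-2-methylpropanoic acid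
Conditions: n-PrSLi (from n-PrSH and n-BuLi), HMPA, rt; cold aq. NH4Cl, crude acid used at once
Reagents that add atoms: none
Why: The thiolate cleaves the ester by SN2 attack at the O-methyl carbon, which does not depend on the heavily hindered acyl carbon, and the base-stable enol ethers are untouched (their methyl groups leave a far poorer leaving group).

Step 6
Reactants: 10 2-[2,6-dimethoxy-1-(3-methylbut-2-en-1-yl)cyclohexa-2,5-dien-1-yl]-2-methylpropanoic acid
Product: 12 1-diazo-3-[2,6-dimethoxy-1-(3-methylbut-2-en-1-yl)cyclohexa-2,5-dien-1-yl]-3-methylbutan-2-one, via acid chloride 11 (not isolated)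
Conditions: 1-chloro-N,N,2-trimethylprop-1-en-1-amine, CH2Cl2, 0 °C; then CH2N2 (excess), Et2O, 0 °C to rt
Reagents that add atoms: diazomethane, C=[N+]=[N-]
Why: Neutral acid chloride formation followed by acylation of diazomethane gives the terminal α-diazo ketone; the acid chloride has no α-hydrogen, so no ketene pathway competes, though the hindered carbonyl will need time.

Step 7
Reactants: 12 1-diazo-3-[2,6-dimethoxy-1-(3-methylbut-2-en-1-yl)cyclohexa-2,5-dien-1-yl]-3-methylbutan-2-one
Product: 13 (1R,2S,6S,9R)-1,5-dimethoxy-7,7-dimethyl-6-(3-methylbut-2-en-1-yl)tricyclo[4.3.0.0(2,9)]non-4-en-8-one (target locants: 1S,5S,6R,9R; C9 carries the cyclopropane methoxy group)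
Conditions: (CuOTf)2·C6H6 (5 mol %), (S,S)-t-Bu-box [2,2′-(propane-2,2-diyl)bis((4S)-4-tert-butyl-4,5-dihydro-1,3-oxazole), 12 mol %], toluene, slow addition of 12, rt to 40 °C
Reagents that add atoms: none
Why: The copper triflate/bis(oxazoline) complex turns the diazoketone into an electrophilic carbene of monovalent copper at C6, which adds to one of the two enantiotopic enol ether bonds (C9=C5) in an asynchronous concerted [2+1] step; this is the known copper-catalysed intramolecular cyclopropanation of an α-diazo ketone onto an enol ether, run here as a desymmetrisation. The cyclopentanone (C1–C8–C7–C6–C9) closes in the 5-exo sense as C6 bonds to the near alkene carbon C9, and the cyclopropane (C5–C6–C9) closes in the same event as C6–C5 forms. Because the tether hangs from C1, the carbene reaches the alkene only on the face syn to the tether, so the relative configuration of C1, C5, C6 and C9 is fixed by the cis fusion, and the absolute configuration of all four follows from which enol ether the chiral ligand selects. C1 lies on the mirror plane of the diene, so this one choice also makes C1 a stereocentre of the sense the target needs. The step needs enantiotopic-group selectivity, which the twofold-symmetric tert-butyl ligand held close to the carbene should provide, and chemoselectivity for the enol ether over the prenyl alkene, which the shorter reach (five- against six-membered ring), the higher nucleophilicity of the enol ether and the gem-dimethyl group folding the chain toward ring A should provide.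

Step 8
Reactants: 13 (1R,2S,6S,9R)-1,5-dimethoxy-7,7-dimethyl-6-(3-methylbut-2-en-1-yl)tricyclo[4.3.0.0(2,9)]non-4-en-8-one
Product: 15 (1S,5S)-2-methoxy-8,8-dimethyl-1-(3-methylbut-2-en-1-yl)bicyclo[3.3.1]non-2-ene-7,9-dione, via silyl enol ether 14 (not isolated)
Conditions: Me3SiI, (Me3Si)2NH (0.2 equiv), CH2Cl2, −78 to −20 °C; then K2CO3 (cat.), MeOH, 0 °C
Reagents that add atoms: none
Why: O-silylation of the C7 ketone triggers heterolysis of the strained C6–C9 bond that lies between the methoxy donor and the ketone acceptor (donor–acceptor cyclopropane fragmentation), iodide demethylates the C9 oxocarbenium to the bridge ketone, and methanolysis of the C6=C7 silyl enol ether frees the C7 ketone; the medium is aprotic and buffered so that the C2 enol ether is kept, and C1 and C5 are not touched.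

Step 9
Reactants: 15 (1S,5S)-2-methoxy-8,8-dimethyl-1-(3-methylbut-2-en-1-yl)bicyclo[3.3.1]non-2-ene-7,9-dione
Product: 16 (1S,5R)-2-methoxy-8,8-dimethyl-1-(3-methylbut-2-en-1-yl)bicyclo[3.3.1]non-2-ene-4,7,9-trione
Conditions: t-BuOOH, PhI(OAc)2, K2CO3 (0.5 equiv), EtOAc, −20 °C
Reagents that add atoms: tert-butyl hydroperoxide, CC(C)(C)OO
Why: tert-Butylperoxy radicals abstract hydrogen from C4, the only methylene allylic to the electron-rich enol ether, and the allylic peroxide collapses to the ketone, an allylic oxidation of a cyclic enol ether to its vinylogous ester.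

Step 10
Reactants: 16 (1S,5R)-2-methoxy-8,8-dimethyl-1-(3-methylbut-2-en-1-yl)bicyclo[3.3.1]non-2-ene-4,7,9-trione
Product: 17 (1S,5R)-2-methoxy-7-(methoxymethylidene)-8,8-dimethyl-1-(3-methylbut-2-en-1-yl)bicyclo[3.3.1]non-2-ene-4,9-dione (E/Z mixture)
Conditions: Ph3P(CH2OMe)Cl, KN(SiMe3)2, THF, 0 °C; then 16, 0 °C to rt
Reagents that add atoms: (methoxymethyl)triphenylphosphonium chloride, [Cl-].COC[P+](c1ccccc1)(c1ccccc1)c1ccccc1
Why: Wittig methoxymethylenation should take place at C7 alone, because C9 is shielded by two bridgeheads and the axial C8 methyl and C4 is a weakly electrophilic vinylogous ester carbonyl.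

Step 11
Reactants: 17 (1S,5R)-2-methoxy-7-(methoxymethylidene)-8,8-dimethyl-1-(3-methylbut-2-en-1-yl)bicyclo[3.3.1]non-2-ene-4,9-dione
Product: 19 (1S,5R,7S)-2-methoxy-8,8-dimethyl-1-(3-methylbut-2-en-1-yl)-4,9-dioxobicyclo[3.3.1]non-2-ene-7-carbaldehyde (formyl exo, anti to ring A), via endo aldehyde 18 (not isolated)
Conditions: 1 M aq. HCl, THF, 0 °C to rt; then DBU (0.2 equiv), CH2Cl2, rt
Reagents that add atoms: water, O
Why: Enol ether hydrolysis (protonation at C7, water on the oxocarbenium) gives the aldehyde, and base equilibration through its enol should place the formyl group exo, equatorial on chair ring B and away from ring A, which sets C7 under thermodynamic control; the hindered vinylogous methyl ester should survive the dilute acid.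

Step 12
Reactants: 19 (1S,5R,7S)-2-methoxy-8,8-dimethyl-1-(3-methylbut-2-en-1-yl)-4,9-dioxobicyclo[3.3.1]non-2-ene-7-carbaldehyde
Product: 21 2-[(1S,5R,7R)-2-methoxy-8,8-dimethyl-1-(3-methylbut-2-en-1-yl)-4,9-dioxobicyclo[3.3.1]non-2-en-7-yl]acetaldehyde, via enol ether 20 (not isolated)
Conditions: Ph3P(CH2OMe)Cl, KN(SiMe3)2, THF, −78 to 0 °C; then 1 M aq. HCl, THF, rt
Reagents that add atoms: (methoxymethyl)triphenylphosphonium chloride, [Cl-].COC[P+](c1ccccc1)(c1ccccc1)c1ccccc1; water, O
Why: A second Wittig methoxymethylenation (the aldehyde reacts far faster than the hindered ketones) and enol ether hydrolysis add one carbon, after which C7 is no longer α to a carbonyl and its exo configuration is locked.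

Step 13
Reactants: 21 2-[(1S,5R,7R)-2-methoxy-8,8-dimethyl-1-(3-methylbut-2-en-1-yl)-4,9-dioxobicyclo[3.3.1]non-2-en-7-yl]acetaldehyde
Product: 22 (1S,5R,7S)-2-methoxy-8,8-dimethyl-1,7-bis(3-methylbut-2-en-1-yl)bicyclo[3.3.1]non-2-ene-4,9-dione
Conditions: i-PrPPh3I, n-BuLi, THF, 0 °C; then 21, −78 to 0 °C
Reagents that add atoms: isopropyltriphenylphosphonium iodide, [I-].CC(C)[P+](c1ccccc1)(c1ccccc1)c1ccccc1
Why: Wittig olefination of the aldehyde with the non-stabilised isopropylidene ylide completes the C7 prenyl group, while the hindered C9 ketone and the vinylogous ester do not react at low temperature.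

Step 14
Reactants: 22 (1S,5R,7S)-2-methoxy-8,8-dimethyl-1,7-bis(3-methylbut-2-en-1-yl)bicyclo[3.3.1]non-2-ene-4,9-dione; 23 geranyl bromide ((2E)-1-bromo-3,7-dimethylocta-2,6-diene)
Product: 24 (1S,5R,7S)-5-[(2E)-3,7-dimethylocta-2,6-dien-1-yl]-2-methoxy-8,8-dimethyl-1,7-bis(3-methylbut-2-en-1-yl)bicyclo[3.3.1]non-2-ene-4,9-dione
Conditions: LiN(i-Pr)2, THF, −78 °C; then 23, −78 to 0 °C
Reagents that add atoms: none
Why: Bridgehead lithiation at C5, which is flanked by the C4 and C9 carbonyls, and SN2 alkylation with the allylic bromide is known on this ring system; the bridgehead cannot invert and the E alkene of the geranyl group is carried over.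

Step 15
Reactants: 25 3,4-dihydroxybenzoic acid
Product: 26 tert-butyldimethylsilyl 3,4-bis(tert-butyldimethylsilyloxy)benzoate
Conditions: t-BuMe2SiCl (3.5 equiv), imidazole, DMF, rt
Reagents that add atoms: tert-butyldimethylsilyl chloride, CC(C)(C)[Si](C)(C)Cl
Why: Imidazole-promoted silylation covers both phenols and the acid in one operation.

Step 16
Reactants: 26 tert-butyldimethylsilyl 3,4-bis(tert-butyldimethylsilyloxy)benzoate
Product: 27 3,4-bis(tert-butyldimethylsilyloxy)benzoyl chloride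
Conditions: (COCl)2, DMF (cat.), CH2Cl2, 0 °C to rt
Reagents that add atoms: oxalyl chloride, ClC(=O)C(Cl)=O
Why: The silyl ester is converted directly into the acid chloride by the chloroiminium species under neutral conditions, so the aryl silyl ethers are kept.

Step 17
Reactants: 24 (1S,5R,7S)-5-[(2E)-3,7-dimethylocta-2,6-dien-1-yl]-2-methoxy-8,8-dimethyl-1,7-bis(3-methylbut-2-en-1-yl)bicyclo[3.3.1]non-2-ene-4,9-dione; 27 3,4-bis(tert-butyldimethylsilyloxy)benzoyl chloride
Product: 28 (1S,5S,7S)-3-[3,4-bis(tert-butyldimethylsilyloxy)benzoyl]-5-[(2E)-3,7-dimethylocta-2,6-dien-1-yl]-2-methoxy-8,8-dimethyl-1,7-bis(3-methylbut-2-en-1-yl)bicyclo[3.3.1]non-2-ene-4,9-dione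
Conditions: lithium 2,2,6,6-tetramethylpiperidide (from 2,2,6,6-tetramethylpiperidine and n-BuLi), THF, −78 °C; then 27, −78 °C
Reagents that add atoms: none
Why: With both bridgeheads substituted, the hindered amide removes the vinylic C3 hydrogen of the vinylogous ester and the vinyllithium is C-acylated by the acid chloride, as known for 3-aroylation of this ring system.

Step 18
Reactants: 28 (1S,5S,7S)-3-[3,4-bis(tert-butyldimethylsilyloxy)benzoyl]-5-[(2E)-3,7-dimethylocta-2,6-dien-1-yl]-2-methoxy-8,8-dimethyl-1,7-bis(3-methylbut-2-en-1-yl)bicyclo[3.3.1]non-2-ene-4,9-dione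
Product: 29 (1R,5R,7S)-3-(3,4-dihydroxybenzoyl)-5-[(2E)-3,7-dimethylocta-2,6-dien-1-yl]-4-hydroxy-8,8-dimethyl-1,7-bis(3-methylbut-2-en-1-yl)bicyclo[3.3.1]non-3-ene-2,9-dione (CNP0160101.4)
Conditions: LiOH·H2O, degassed 1,4-dioxane/H2O, 90 °C, Ar; then cold dilute HCl to pH 3–4
Reagents that add atoms: lithium hydroxide, [Li+].[OH-]
Why: Hydroxide adds to C2, which is β to both the C4 and the aroyl carbonyl, and expels methoxide (vinylogous ester hydrolysis), and it also cleaves both aryl silyl ethers, giving the enolised triketone and the catechol without touching C1, C5 or C7; air is excluded to protect the catecholate.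

**Compound list**

1 | 2,6-dimethoxybenzoic acid | COc1cccc(OC)c1C(O)=O | starting material
2 | prenyl bromide (1-bromo-3-methylbut-2-ene) | CC(C)=CCBr | starting material
3 | 2,6-dimethoxy-1-(3-methylbut-2-en-1-yl)cyclohexa-2,5-diene-1-carboxylic acid | COC1=CCC=C(OC)C1(CC=C(C)C)C(O)=O | intermediate
4 | 2,6-dimethoxy-1-(3-methylbut-2-en-1-yl)cyclohexa-2,5-diene-1-carbonyl chloride (not isolated) | COC1=CCC=C(OC)C1(CC=C(C)C)C(Cl)=O | intermediate
5 | 2-diazo-1-[2,6-dimethoxy-1-(3-methylbut-2-en-1-yl)cyclohexa-2,5-dien-1-yl]ethan-1-one | COC1=CCC=C(OC)C1(CC=C(C)C)C(=O)C=[N+]=[N-] | intermediate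
6 | 2-[2,6-dimethoxy-1-(3-methylbut-2-en-1-yl)cyclohexa-2,5-dien-1-yl]ethen-1-one (ketene, not isolated) | COC1=CCC=C(OC)C1(CC=C(C)C)C=C=O | intermediate
7 | methyl 2-[2,6-dimethoxy-1-(3-methylbut-2-en-1-yl)cyclohexa-2,5-dien-1-yl]acetate | COC1=CCC=C(OC)C1(CC=C(C)C)CC(=O)OC | intermediate
8 | methyl 2-[2,6-dimethoxy-1-(3-methylbut-2-en-1-yl)cyclohexa-2,5-dien-1-yl]propanoate (racemic, not isolated) | COC1=CCC=C(OC)C1(CC=C(C)C)C(C)C(=O)OC | intermediate
9 | methyl 2-[2,6-dimethoxy-1-(3-methylbut-2-en-1-yl)cyclohexa-2,5-dien-1-yl]-2-methylpropanoate | COC1=CCC=C(OC)C1(CC=C(C)C)C(C)(C)C(=O)OC | intermediate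
10 | 2-[2,6-dimethoxy-1-(3-methylbut-2-en-1-yl)cyclohexa-2,5-dien-1-yl]-2-methylpropanoic acid | COC1=CCC=C(OC)C1(CC=C(C)C)C(C)(C)C(O)=O | intermediate
11 | 2-[2,6-dimethoxy-1-(3-methylbut-2-en-1-yl)cyclohexa-2,5-dien-1-yl]-2-methylpropanoyl chloride (not isolated) | COC1=CCC=C(OC)C1(CC=C(C)C)C(C)(C)C(Cl)=O | intermediate
12 | 1-diazo-3-[2,6-dimethoxy-1-(3-methylbut-2-en-1-yl)cyclohexa-2,5-dien-1-yl]-3-methylbutan-2-one | COC1=CCC=C(OC)C1(CC=C(C)C)C(C)(C)C(=O)C=[N+]=[N-] | intermediate
13 | (1R,2S,6S,9R)-1,5-dimethoxy-7,7-dimethyl-6-(3-methylbut-2-en-1-yl)tricyclo[4.3.0.0(2,9)]non-4-en-8-one | COC1=CC[C@H]2[C@H]3C(=O)C(C)(C)[C@]1(CC=C(C)C)[C@@]23OC | intermediate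
14 | (1S,5S)-2-methoxy-8,8-dimethyl-1-(3-methylbut-2-en-1-yl)-7-(trimethylsilyloxy)bicyclo[3.3.1]nona-2,6-dien-9-one (not isolated) | [C@@H]12C=C(O[Si](C)(C)C)C(C)(C)[C@@](CC=C(C)C)(C(OC)=CC1)C2=O | intermediate
15 | (1S,5S)-2-methoxy-8,8-dimethyl-1-(3-methylbut-2-en-1-yl)bicyclo[3.3.1]non-2-ene-7,9-dione | [C@@H]12CC(=O)C(C)(C)[C@@](CC=C(C)C)(C(OC)=CC1)C2=O | intermediate
16 | (1S,5R)-2-methoxy-8,8-dimethyl-1-(3-methylbut-2-en-1-yl)bicyclo[3.3.1]non-2-ene-4,7,9-trione | [C@@H]12CC(=O)C(C)(C)[C@@](CC=C(C)C)(C(OC)=CC1=O)C2=O | intermediate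
17 | (1S,5R)-2-methoxy-7-(methoxymethylidene)-8,8-dimethyl-1-(3-methylbut-2-en-1-yl)bicyclo[3.3.1]non-2-ene-4,9-dione (E/Z mixture) | [C@@H]12CC(=COC)C(C)(C)[C@@](CC=C(C)C)(C(OC)=CC1=O)C2=O | intermediate
18 | (1S,5R,7R)-2-methoxy-8,8-dimethyl-1-(3-methylbut-2-en-1-yl)-4,9-dioxobicyclo[3.3.1]non-2-ene-7-carbaldehyde (formyl endo, not isolated) | [C@@H]12C[C@@H](C=O)C(C)(C)[C@@](CC=C(C)C)(C(OC)=CC1=O)C2=O | intermediate
19 | (1S,5R,7S)-2-methoxy-8,8-dimethyl-1-(3-methylbut-2-en-1-yl)-4,9-dioxobicyclo[3.3.1]non-2-ene-7-carbaldehyde (formyl exo) | [C@@H]12C[C@H](C=O)C(C)(C)[C@@](CC=C(C)C)(C(OC)=CC1=O)C2=O | intermediate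
20 | (1S,5R,7R)-2-methoxy-7-(2-methoxyethenyl)-8,8-dimethyl-1-(3-methylbut-2-en-1-yl)bicyclo[3.3.1]non-2-ene-4,9-dione (E/Z mixture, not isolated) | [C@@H]12C[C@H](C=COC)C(C)(C)[C@@](CC=C(C)C)(C(OC)=CC1=O)C2=O | intermediate
21 | 2-[(1S,5R,7R)-2-methoxy-8,8-dimethyl-1-(3-methylbut-2-en-1-yl)-4,9-dioxobicyclo[3.3.1]non-2-en-7-yl]acetaldehyde | [C@@H]12C[C@H](CC=O)C(C)(C)[C@@](CC=C(C)C)(C(OC)=CC1=O)C2=O | intermediate
22 | (1S,5R,7S)-2-methoxy-8,8-dimethyl-1,7-bis(3-methylbut-2-en-1-yl)bicyclo[3.3.1]non-2-ene-4,9-dione | [C@@H]12C[C@H](CC=C(C)C)C(C)(C)[C@@](CC=C(C)C)(C(OC)=CC1=O)C2=O | intermediate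
23 | geranyl bromide ((2E)-1-bromo-3,7-dimethylocta-2,6-diene) | CC(C)=CCC/C(C)=C/CBr | starting material
24 | (1S,5R,7S)-5-[(2E)-3,7-dimethylocta-2,6-dien-1-yl]-2-methoxy-8,8-dimethyl-1,7-bis(3-methylbut-2-en-1-yl)bicyclo[3.3.1]non-2-ene-4,9-dione | CC(C)=CCC/C(C)=C/C[C@@]12C[C@H](CC=C(C)C)C(C)(C)[C@@](CC=C(C)C)(C(OC)=CC1=O)C2=O | intermediate
25 | 3,4-dihydroxybenzoic acid | OC(=O)c1ccc(O)c(O)c1 | starting material
26 | tert-butyldimethylsilyl 3,4-bis(tert-butyldimethylsilyloxy)benzoate | CC(C)(C)[Si](C)(C)OC(=O)c1ccc(O[Si](C)(C)C(C)(C)C)c(O[Si](C)(C)C(C)(C)C)c1 | intermediate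
27 | 3,4-bis(tert-butyldimethylsilyloxy)benzoyl chloride | ClC(=O)c1ccc(O[Si](C)(C)C(C)(C)C)c(O[Si](C)(C)C(C)(C)C)c1 | intermediate
28 | (1S,5S,7S)-3-[3,4-bis(tert-butyldimethylsilyloxy)benzoyl]-5-[(2E)-3,7-dimethylocta-2,6-dien-1-yl]-2-methoxy-8,8-dimethyl-1,7-bis(3-methylbut-2-en-1-yl)bicyclo[3.3.1]non-2-ene-4,9-dione | CC(C)=CCC/C(C)=C/C[C@@]12C[C@H](CC=C(C)C)C(C)(C)[C@@](CC=C(C)C)(C(OC)=C(C(=O)c3ccc(O[Si](C)(C)C(C)(C)C)c(O[Si](C)(C)C(C)(C)C)c3)C1=O)C2=O | intermediate
29 | (1R,5R,7S)-3-(3,4-dihydroxybenzoyl)-5-[(2E)-3,7-dimethylocta-2,6-dien-1-yl]-4-hydroxy-8,8-dimethyl-1,7-bis(3-methylbut-2-en-1-yl)bicyclo[3.3.1]non-3-ene-2,9-dione | CC(C)=CCC/C(C)=C/C[C@@]12C[C@H](CC=C(C)C)C(C)(C)[C@@](CC=C(C)C)(C(=O)C(C(=O)c3ccc(O)c(O)c3)=C1O)C2=O | target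

**Step count**

Total: 18 steps. Longest linear sequence: 16 steps (steps 1–14, 17, 18, from 2,6-dimethoxybenzoic acid); steps 15 and 16 make the aroyl chloride in a side branch.

**Steps most likely to fail, with fallbacks**

1. Step 7. The ligand may discriminate poorly between the two enantiotopic enol ethers, or the carbene may be diverted into oxonium ylide formation at a methoxy oxygen or into addition to the prenyl alkene. The fallback sets out from 10 and comes back at 15. Acid chloride 11, made from 10 as in step 6, is added to PhSO2CH2Li (THF, −78 °C) to give the β-keto sulfone F1. Diazo transfer with 4-acetamidobenzenesulfonyl azide and Et3N in MeCN gives the α-diazo-β-keto sulfone F2. Its acceptor/acceptor copper carbene, formed with (CuOTf)2·C6H6 and t-Bu-box (whichever enantiomer leads from F2 to the required C1 configuration), belongs to a class known to give high selectivity in desymmetrising intramolecular cyclopropanation, and should give the sulfonyl cyclopropane F3. Opening with Me3SiI as in step 8 then gives the 6-sulfonyl diketone F4, and SmI2 (THF/MeOH, −78 °C) removes the sulfonyl group α to the C7 ketone to give 15.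

2. Step 9. Hydrogen abstraction at the allylic C–H bonds of the prenyl group may compete with abstraction at C4, or the enol ether may be over-oxidised. The fallback sets out from 15 and comes back at 16, and avoids C–H oxidation. Mild acid hydrolysis (1 M HCl, THF) of the enol ether gives the 2,7,9-trione F5. IBX (DMSO/toluene, 70 °C) dehydrogenates the C2 ketone to the C3=C4 enone F6; C1 is quaternary, and the C7 ketone could only form a bridgehead alkene. Tsuji–Wacker oxidation of the enone (Na2PdCl4 cat., t-BuOOH, AcOH/H2O, 50 °C) puts oxygen on C4 and gives the 2,4-diketone F7. O-Methylation with Me3SiCHN2 in toluene/MeOH gives 16 together with the regioisomeric 4-methoxy vinylogous ester F8, which is separated and returned to F7 by LiOH hydrolysis.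

3. Step 10. The ylide may act as a base (enolisation of the hindered C7 ketone toward C6, deprotonation at C5) rather than add to C7, so that conversion stalls. The fallback sets out from 16 and comes back at 19. KN(SiMe3)2 and PhNTf2 (THF, −78 °C) convert the C7 ketone, which can enolise only toward C6, into the vinyl triflate F9. Carbonylative reduction with Pd(PPh3)4, CO (1 atm), Bu3SnH and LiCl in THF at 50 °C gives the enal F10. Conjugate reduction with [(Ph3P)CuH]6 (benzene, rt) spares the ketones and the prenyl alkene and gives the saturated aldehyde as a mixture of 18 and 19, which DBU equilibrates to 19 as in step 11.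

**Further compounds**

F1 | step 7 | 4-[2,6-dimethoxy-1-(3-methylbut-2-en-1-yl)cyclohexa-2,5-dien-1-yl]-4-methyl-1-(phenylsulfonyl)pentan... written as 3-[2,6-dimethoxy-1-(3-methylbut-2-en-1-yl)cyclohexa-2,5-dien-1-yl]-3-methyl-1-(phenylsulfonyl)butan-2-one | COC1=CCC=C(OC)C1(CC=C(C)C)C(C)(C)C(=O)CS(=O)(=O)c1ccccc1
F2 | step 7 | 1-diazo-3-[2,6-dimethoxy-1-(3-methylbut-2-en-1-yl)cyclohexa-2,5-dien-1-yl]-3-methyl-1-(phenylsulfonyl)butan-2-one | COC1=CCC=C(OC)C1(CC=C(C)C)C(C)(C)C(=O)C(=[N+]=[N-])S(=O)(=O)c1ccccc1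
F3 | step 7 | 1,5-dimethoxy-7,7-dimethyl-6-(3-methylbut-2-en-1-yl)-9-(phenylsulfonyl)tricyclo[4.3.0.0(2,9)]non-4-en-8-one (ring configuration as in 13) | COC1=CC[C@H]2[C@@]3(S(=O)(=O)c4ccccc4)C(=O)C(C)(C)[C@]1(CC=C(C)C)[C@@]23OC
F4 | step 7 | 2-methoxy-8,8-dimethyl-1-(3-methylbut-2-en-1-yl)-6-(phenylsulfonyl)bicyclo[3.3.1]non-2-ene-7,9-dione (C1, C5 as in 15; C6 epimers) | [C@@H]12C(S(=O)(=O)c3ccccc3)C(=O)C(C)(C)[C@@](CC=C(C)C)(C(OC)=CC1)C2=O
F5 | step 9 | 8,8-dimethyl-1-(3-methylbut-2-en-1-yl)bicyclo[3.3.1]nonane-2,7,9-trione (C1, C5 as in 15) | [C@@H]12CC(=O)C(C)(C)[C@@](CC=C(C)C)(C(=O)CC1)C2=O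
F6 | step 9 | 8,8-dimethyl-1-(3-methylbut-2-en-1-yl)bicyclo[3.3.1]non-3-ene-2,7,9-trione (C1, C5 as in 15) | [C@@H]12CC(=O)C(C)(C)[C@@](CC=C(C)C)(C(=O)C=C1)C2=O
F7 | step 9 | 8,8-dimethyl-1-(3-methylbut-2-en-1-yl)bicyclo[3.3.1]nonane-2,4,7,9-tetraone (enolised 2,4-diketone; C1, C5 as in 16) | [C@@H]12CC(=O)C(C)(C)[C@@](CC=C(C)C)(C(=O)CC1=O)C2=O
F8 | step 9 | 4-methoxy-8,8-dimethyl-1-(3-methylbut-2-en-1-yl)bicyclo[3.3.1]non-3-ene-2,7,9-trione (regioisomer of 16) | [C@@H]12CC(=O)C(C)(C)[C@@](CC=C(C)C)(C(=O)C=C1OC)C2=O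
F9 | step 10 | 2-methoxy-8,8-dimethyl-1-(3-methylbut-2-en-1-yl)-4,9-dioxobicyclo[3.3.1]nona-2,6-dien-7-yl trifluoromethanesulfonate (C1, C5 as in 16) | [C@@H]12C=C(OS(=O)(=O)C(F)(F)F)C(C)(C)[C@@](CC=C(C)C)(C(OC)=CC1=O)C2=O
F10 | step 10 | 2-methoxy-8,8-dimethyl-1-(3-methylbut-2-en-1-yl)-4,9-dioxobicyclo[3.3.1]nona-2,6-diene-7-carbaldehyde (C1, C5 as in 16) | [C@@H]12C=C(C=O)C(C)(C)[C@@](CC=C(C)C)(C(OC)=CC1=O)C2=O
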